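**Retrosynthetic overview**

1. Numbering: C1–C11 are the ring carbons in the order of the target SMILES (C1 CH–O-senecioyl, C2 CH2, C3 CH–O-isovaleryl, C4 CMe2, C7 C=O, C8=C9, C11 quaternary C–Me). The route rests on the cyclobutane C5–C6–C11–C10 spanned by C7–C8–C9 (a bicyclo[3.1.1]heptenone), with C5 carried as a cyclobutanone that is born from a C5 cyclopropanol.
2. Last operations: senecioate at C1, C7 carbonyl by allylic oxidation of C8=C9, C5–H by radical deoxygenation, isovalerate at C3.
3. Seven-membered ring (C1–C2–C3–C4–C5–C10–C11), closed third: bond C4–C5 by reductive aldol of an enone hung from C1, after a catalyst-controlled aldol has joined C2–C4 to the C1 aldehyde.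
4. Six-membered ring (bond C7–C8) and cyclobutanone (bond C6–C11), closed together, second: aldehyde Prins cyclisation of a cis-vinyl silyloxycyclopropane, ended by cyclopropanol-to-cyclobutanone ring expansion.
5. Cyclopropane (C5, C10, C11), closed first: asymmetric rhodium-carbenoid addition of methyl 2-diazopropanoate to an E-2-silyloxy-1,3-diene made from a lactone and vinylmagnesium bromide.

Key step: step 11

Remark: (S)-4-methyldihydrofuran-2(3H)-one (3) is taken as a commercial chiral building block; its stereocentre (C9) is destroyed in step 12 and serves only to make every earlier intermediate a single diastereomer.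

**Route**

Step 1
Reactants: 1 methyl 2-methyl-3-oxobutanoate
Product: 2 methyl 2-diazopropanoate
Conditions: 4-acetamidobenzenesulfonyl azide, DBU, MeCN, 0 °C to rt
Reagents that add atoms: 4-acetamidobenzenesulfonyl azide, CC(=O)Nc1ccc(cc1)S(=O)(=O)N=[N+]=[N-]
Why: Regitz-type deacylative diazo transfer: the azide delivers N2 to the enolate carbon and the acetyl group is expelled onto the sulfonamide nitrogen, which gives the α-methyl diazo ester directly; no stereocentre is formed.

Step 2
Reactants: 3 (S)-4-methyldihydrofuran-2(3H)-one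
Product: 4 (S)-4-hydroxy-N-methoxy-N,3-dimethylbutanamide
Conditions: MeNH(OMe)·HCl, i-PrMgCl, THF, −20 to 0 °C
Reagents that add atoms: N,O-dimethylhydroxylamine hydrochloride, CNOC.Cl
Why: Weinreb amide formation by ring-opening aminolysis of the lactone with the magnesium amide of N,O-dimethylhydroxylamine; the C9 stereocentre of 3 is not involved.

Step 3
Reactants: 4 (S)-4-hydroxy-N-methoxy-N,3-dimethylbutanamide
Product: 5 (S)-N-methoxy-N,3-dimethyl-4-(triethylsilyloxy)butanamide
Conditions: Et3SiCl, imidazole, CH2Cl2, 0 °C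
Reagents that add atoms: chlorotriethylsilane, CC[Si](Cl)(CC)CC
Why: Routine silylation of a primary alcohol, which blocks relactonisation and puts the most acid-labile silyl group of the route on O8.

Step 4
Reactants: 5 (S)-N-methoxy-N,3-dimethyl-4-(triethylsilyloxy)butanamide; 6 vinylmagnesium bromide
Product: 7 (S)-5-methyl-6-(triethylsilyloxy)hex-1-en-3-one
Conditions: THF, −20 to 0 °C; inverse quench into cold aq. citric acid
Reagents that add atoms: none
Why: Weinreb ketone synthesis: the chelated tetrahedral adduct resists a second addition and collapses to the vinyl ketone only on the acidic inverse quench, which also keeps the released amine from adding to the enone.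

Step 5
Reactants: 7 (S)-5-methyl-6-(triethylsilyloxy)hex-1-en-3-one
Product: 8 (3E,5S)-5-methyl-3,6-bis(triethylsilyloxy)hexa-1,3-diene
Conditions: 2,2,6,6-tetramethylpiperidine, n-BuLi, LiBr, THF, −78 °C; 7 and Et3SiCl added together (in situ quench), −78 to −40 °C
Reagents that add atoms: chlorotriethylsilane, CC[Si](Cl)(CC)CC
Why: Kinetic α′-deprotonation of a vinyl ketone with a hindered lithium amide and in situ silylation (Ireland-type E(O)-enolate control, reinforced by LiBr) should give the 3E enol ether, the geometry in which the vinyl group and the C9 chain are cis on C5=C10.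

Step 6
Reactants: 8 (3E,5S)-5-methyl-3,6-bis(triethylsilyloxy)hexa-1,3-diene; 2 methyl 2-diazopropanoate
Product: 9 methyl (1R,2S,3R)-1-methyl-2-(triethylsilyloxy)-3-[(2S)-1-(triethylsilyloxy)propan-2-yl]-2-vinylcyclopropane-1-carboxylate (ester cis to the silyloxy group and to H on C10; C11 methyl, vinyl and side chain on the other face)
Conditions: the appropriate enantiomer of Rh2(PTTL)4 (dirhodium tetrakis[N-phthaloyl-tert-leucinate], 1 mol %), hexanes, −78 °C, slow addition of 2
Reagents that add atoms: none
Why: Rhodium-carbenoid cyclopropanation of a silyl enol ether with an α-alkyl-α-diazo ester under bulky-carboxylate, low-temperature conditions that hold back β-hydride elimination; the addition is stereospecific, so the cis vinyl/C9 relation of the E-enol ether is kept, the ester takes the less crowded side next to C10–H and the silyloxy group (as in exo-selective additions to 1-silyloxycycloalkenes), which leaves the C11 methyl cis to vinyl and chain, and the chiral catalyst picks the enol ether face, the fixed C9 centre turning any facial leakage into a separable diastereomer.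

Step 7
Reactants: 9 methyl (1R,2S,3R)-1-methyl-2-(triethylsilyloxy)-3-[(2S)-1-(triethylsilyloxy)propan-2-yl]-2-vinylcyclopropane-1-carboxylate
Product: 10 [(1S,2S,3R)-1-methyl-2-(triethylsilyloxy)-3-[(2S)-1-(triethylsilyloxy)propan-2-yl]-2-vinylcyclopropyl]methanol
Conditions: LiAlH4, Et2O, −20 to 0 °C; aq. Rochelle salt
Reagents that add atoms: none
Why: Hydride reduction of the ester to the primary alcohol (C1); 2-silyloxycyclopropane esters are known to survive LiAlH4 at low temperature without ring opening.

Step 8
Reactants: 10 [(1S,2S,3R)-1-methyl-2-(triethylsilyloxy)-3-[(2S)-1-(triethylsilyloxy)propan-2-yl]-2-vinylcyclopropyl]methanol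
Product: 11 tert-butyldimethylsilyl ether of 10 (C1–OTBS, C5–OSiEt3, C8–OSiEt3)
Conditions: t-BuMe2SiCl, imidazole, DMF, 0 °C to rt
Reagents that add atoms: tert-butylchlorodimethylsilane, CC(C)(C)[Si](C)(C)Cl
Why: Imidazole-mediated silylation of the neopentyl primary alcohol under non-acidic conditions that spare the silyloxycyclopropane.

Step 9
Reactants: 11 tert-butyldimethylsilyl ether of 10
Product: 12 (2S)-2-[(1R,2S,3S)-3-[(tert-butyldimethylsilyloxy)methyl]-3-methyl-2-(triethylsilyloxy)-2-vinylcyclopropyl]propan-1-ol
Conditions: PPTS (cat.), MeOH–CH2Cl2, −10 to 0 °C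
Reagents that add atoms: none
Why: Acid-catalysed methanolysis distinguishes silyl ethers by steric access, so the primary triethylsilyl ether at O8 should go well before the tertiary cyclopropyl triethylsilyl ether and the primary tert-butyldimethylsilyl ether.

Step 10
Reactants: 12 (2S)-2-[(1R,2S,3S)-3-[(tert-butyldimethylsilyloxy)methyl]-3-methyl-2-(triethylsilyloxy)-2-vinylcyclopropyl]propan-1-ol
Product: 13 (2S)-2-[(1R,2S,3S)-3-[(tert-butyldimethylsilyloxy)methyl]-3-methyl-2-(triethylsilyloxy)-2-vinylcyclopropyl]propanal (cis-vinyl silyloxycyclopropane aldehyde)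
Conditions: Dess–Martin periodinane, pyridine, CH2Cl2, 0 °C
Reagents that add atoms: none
Why: Buffered Dess–Martin oxidation gives the α-branched aldehyde under near-neutral conditions, so C9 should not epimerise and the silyloxycyclopropane should stay closed; the aldehyde is used at once.

Step 11
Reactants: 13 (2S)-2-[(1R,2S,3S)-3-[(tert-butyldimethylsilyloxy)methyl]-3-methyl-2-(triethylsilyloxy)-2-vinylcyclopropyl]propanal
Product: 14 (1R,2S,3S,5S,7S)-7-[(tert-butyldimethylsilyloxy)methyl]-3-hydroxy-2,7-dimethylbicyclo[3.1.1]heptan-6-one (C5 ketone, C8 hydroxyl)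
Conditions: Me2AlCl (1.5 equiv), CH2Cl2, −78 to −40 °C; aq. Rochelle salt
Reagents that add atoms: none
Why: Proposed new method: Me2AlCl activates the C8 aldehyde, the terminal vinyl carbon C7 attacks C8 (6-endo cation–olefin closure of ring C5–C6–C7–C8–C9–C10), and the cyclopropylcarbinyl cation developing at C6 is quenched by a 1,2-shift of C11 from C5 to C6 while the silyloxy group becomes the C5 carbonyl and Et3Si+ is lost to chloride, so the cyclobutanone C5–C6–C11–C10 is closed by ring expansion and not by a direct cyclisation. The closest known chemistry is the Prins cyclisation terminated by a pinacol shift and the ring expansion of 1-alkenylcyclopropanols to cyclobutanones induced by protons, halonium ions or epoxidation; an aldehyde carbon as the electrophile for that expansion, with a bridged bicyclo[3.1.1]heptanone as product, has not been shown. C6 is fixed by the cis relation of vinyl group and side chain on the cyclopropane (only this geometry can bridge) together with the suprafacial shift of C11, which moves with retention so that its endo methyl ends over the C7–C9 bridge and CH2OTBS next to C5; C8 should follow from a chair-like closure with the complexed oxygen equatorial and trans to the C9 methyl, and is removed in step 12. The step needs migration of the exocyclic bond C5–C11 and not of the ring-fusion bond C5–C10: C5–C11 overlaps with the empty orbital at C6 in the new six-membered ring and C11 is the more substituted carbon, whereas C5–C10 lies in the ring plane and its shift would give a more strained bicyclo[2.1.1] ketone. It also needs the aldehyde to be activated faster than the silyloxycyclopropane is opened, which is why a mild, proton-scavenging aluminium Lewis acid at −78 °C is chosen over SnCl4 or TiCl4, and the only other closure, 5-exo through C6, would leave a primary cation.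

Step 12
Reactants: 14 (1R,2S,3S,5S,7S)-7-[(tert-butyldimethylsilyloxy)methyl]-3-hydroxy-2,7-dimethylbicyclo[3.1.1]heptan-6-one
Product: 15 (1R,5S,7S)-7-[(tert-butyldimethylsilyloxy)methyl]-2,7-dimethylbicyclo[3.1.1]hept-2-en-6-one (C8=C9 alkene)
Conditions: Burgess reagent, toluene, 70 °C
Reagents that add atoms: none
Why: Burgess dehydration is a syn (Ei) elimination through the sulfamate ester; the equatorial C8–O has the tertiary C9–H on its own face, and the usual preference for the more substituted alkene should give C8=C9, which erases the C8 and C9 stereocentres.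

Step 13
Reactants: 15 (1R,5S,7S)-7-[(tert-butyldimethylsilyloxy)methyl]-2,7-dimethylbicyclo[3.1.1]hept-2-en-6-one
Product: 16 (1R,5S,7S)-7-(hydroxymethyl)-2,7-dimethylbicyclo[3.1.1]hept-2-en-6-one
Conditions: HF·pyridine, pyridine, THF, 0 °C to rt
Reagents that add atoms: none
Why: Fluoride cleavage of the primary silyl ether; ketone and trisubstituted alkene are inert to buffered HF·pyridine.

Step 14
Reactants: 16 (1R,5S,7S)-7-(hydroxymethyl)-2,7-dimethylbicyclo[3.1.1]hept-2-en-6-one
Product: 17 (1R,5S,7S)-2,7-dimethyl-6-oxobicyclo[3.1.1]hept-2-ene-7-carbaldehyde (C1 aldehyde)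
Conditions: Dess–Martin periodinane, pyridine, CH2Cl2, 0 °C to rt
Reagents that add atoms: none
Why: Dess–Martin oxidation of a neopentyl alcohol to an aldehyde that has no α-hydrogen and so cannot epimerise or self-condense.

Step 15
Reactants: 17 (1R,5S,7S)-2,7-dimethyl-6-oxobicyclo[3.1.1]hept-2-ene-7-carbaldehyde; 18 3-methylbut-3-en-2-one (excess)
Product: 19 (1R,5S,7S)-7-[(1R)-1-hydroxy-4-methyl-3-oxopent-4-en-1-yl]-2,7-dimethylbicyclo[3.1.1]hept-2-en-6-one
Conditions: (S,S)-ProPhenol (10 mol %), Et2Zn (20 mol %), 4 Å MS, THF, 0 °C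
Reagents that add atoms: none
Why: Direct catalytic aldol with the dinuclear zinc–ProPhenol system, used here with a methyl vinyl ketone-type donor and a non-enolisable α-quaternary aldehyde; because the bicyclic core is close to mirror-symmetric about the C1 carbonyl the substrate gives no facial bias, and the ligand enantiomer that delivers (R)-carbinols from α-branched aldehydes is relied on to set C1.

Step 16
Reactants: 19 (1R,5S,7S)-7-[(1R)-1-hydroxy-4-methyl-3-oxopent-4-en-1-yl]-2,7-dimethylbicyclo[3.1.1]hept-2-en-6-one
Product: 20 triethylsilyl ether of 19 (C1–OSiEt3)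
Conditions: Et3SiOTf, 2,6-lutidine, CH2Cl2, −78 °C
Reagents that add atoms: triethylsilyl trifluoromethanesulfonate, CC[Si](CC)(CC)OS(=O)(=O)C(F)(F)F
Why: Low-temperature silylation of the hindered secondary alcohol, which also stops retro-aldol and oxa-Michael closure of the β-hydroxy enone.

Step 17
Reactants: 20 triethylsilyl ether of 19
Product: 21 tricyclic β-hydroxy ketone (target numbering: (1R)-C1–OSiEt3, C3 ketone, C4 gem-dimethyl, C5 tertiary OH with C4 cis to C1 across the cyclobutane, C8=C9)
Conditions: [(Ph3P)CuH]6 (stoichiometric in hydride), toluene–THF, −40 to 0 °C; aq. NH4Cl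
Reagents that add atoms: none
Why: Copper hydride reductive aldol cyclisation: hydride goes to the unsubstituted enone terminus and gives the C4 enolate regiospecifically, which adds to the strained C5 ketone; since the enolate hangs from C1 on C11 it can reach only the carbonyl face that lies next to C1, so C4 is placed cis to C1 on the cyclobutane (the face an untethered nucleophile would avoid), and the non-enolisable bridgehead positions leave no other aldol path.

Step 18
Reactants: 21 tricyclic β-hydroxy ketone
Product: 22 tricyclic diol ((1R)-C1–OSiEt3, (3R)-C3–OH, C5–OH, C8=C9)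
Conditions: (S)-2-methyl-CBS-oxazaborolidine, catecholborane, toluene, −78 to −40 °C
Reagents that add atoms: none
Why: Corey–Bakshi–Shibata reduction under catalyst control, the quaternary C4 acting as the large and C2H2 as the small substituent, which with the (S)-catalyst should give the 3R alcohol; catecholborane is used because it does not hydroborate the C8=C9 alkene.

Step 19
Reactants: 22 tricyclic diol
Product: 23 C3 3-methylbutanoate of 22 (C5–OH free)
Conditions: 3-methylbutanoyl chloride, pyridine, DMAP (cat.), CH2Cl2, 0 °C to rt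
Reagents that add atoms: 3-methylbutanoyl chloride, CC(C)CC(Cl)=O
Why: Nucleophile-catalysed acylation that distinguishes the secondary C3 hydroxyl from the much more hindered tertiary C5 hydroxyl.

Step 20
Reactants: 23 C3 3-methylbutanoate of 22
Product: 24 C5 methyl oxalate of 23
Conditions: ClC(O)CO2Me, DMAP, CH2Cl2, 0 °C to rt
Reagents that add atoms: methyl chlorooxoacetate, COC(=O)C(Cl)=O
Why: Acylation of the tertiary alcohol with the very reactive methyl chlorooxoacetate gives the mixed oxalate needed for radical C–O cleavage; with C3 already an ester there is no β-hydroxy ketone left to undergo retro-aldol.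

Step 21
Reactants: 24 C5 methyl oxalate of 23
Product: 25 C5-deoxygenated tricycle ((1R)-C1–OSiEt3, (3R)-C3–O-isovaleryl, C5–H, C8=C9)
Conditions: Bu3SnH (excess, high concentration), AIBN, toluene, 110 °C
Reagents that add atoms: none
Why: Barton-type radical deoxygenation of a tertiary alkyl methyl oxalate with a tin hydride chain; the tertiary C5 radical can take hydrogen only on its open face because C4 is held in the C1–C4 bridge, which fixes C5–H, and a high tin hydride concentration is used to outrun fragmentation of the cyclobutyl radical.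

Step 22
Reactants: 25 C5-deoxygenated tricycle
Product: 26 tricyclic enone (C7 ketone conjugated with C8=C9; C1–OSiEt3, C3–O-isovaleryl)
Conditions: Rh2(cap)4 (dirhodium tetrakis(caprolactamate), 1 mol %), t-BuOOH (70% aq.), K2CO3, CH2Cl2, rt
Reagents that add atoms: tert-butyl hydroperoxide, CC(C)(C)OO
Why: Allylic C–H oxidation with tert-butyl hydroperoxide and a dirhodium caprolactamate catalyst, which for a 1-methylcycloalkene-type alkene oxidises the ring methylene next to the unsubstituted alkene carbon (the α-pinene-to-verbenone pattern), here C7.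

Step 23
Reactants: 26 tricyclic enone
Product: 27 C1 alcohol (C3–O-isovaleryl, C7 enone)
Conditions: HF·pyridine, pyridine, THF, 0 °C
Reagents that add atoms: none
Why: Buffered fluoride desilylation of the secondary triethylsilyl ether; the slightly acidic medium avoids 1,3-acyl migration from O3 to O1.

Step 24
Reactants: 27 C1 alcohol
Product: 28 target diester CNP0335239.1
Conditions: 3-methylbut-2-enoic acid, 2,4,6-trichlorobenzoyl chloride, Et3N, THF; then 27, DMAP, toluene, rt
Reagents that add atoms: 3-methylbut-2-enoic acid, CC(C)=CC(O)=O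
Why: Yamaguchi esterification through the mixed 2,4,6-trichlorobenzoic anhydride acylates the hindered C1 alcohol and avoids the deconjugation to the β,γ-unsaturated ester that 3-methylbut-2-enoyl chloride suffers with amine bases.

**Compound list**

1 | methyl 2-methyl-3-oxobutanoate | COC(=O)C(C)C(C)=O | starting material
2 | methyl 2-diazopropanoate | COC(=O)C(C)=[N+]=[N-] | intermediate
3 | (S)-4-methyldihydrofuran-2(3H)-one | C[C@@H]1COC(=O)C1 | starting material
4 | (S)-4-hydroxy-N-methoxy-N,3-dimethylbutanamide | CON(C)C(=O)C[C@H](C)CO | intermediate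
5 | (S)-N-methoxy-N,3-dimethyl-4-(triethylsilyloxy)butanamide | CON(C)C(=O)C[C@H](C)CO[Si](CC)(CC)CC | intermediate
6 | vinylmagnesium bromide | C=C[Mg]Br | starting material
7 | (S)-5-methyl-6-(triethylsilyloxy)hex-1-en-3-one | C=CC(=O)C[C@H](C)CO[Si](CC)(CC)CC | intermediate
8 | (3E,5S)-5-methyl-3,6-bis(triethylsilyloxy)hexa-1,3-diene | C=C/C(O[Si](CC)(CC)CC)=C\[C@H](C)CO[Si](CC)(CC)CC | intermediate
9 | methyl (1R,2S,3R)-1-methyl-2-(triethylsilyloxy)-3-[(2S)-1-(triethylsilyloxy)propan-2-yl]-2-vinylcyclopropane-1-carboxylate | COC(=O)[C@]1(C)[C@@H]([C@H](C)CO[Si](CC)(CC)CC)[C@@]1(O[Si](CC)(CC)CC)C=C | intermediate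
10 | [(1S,2S,3R)-1-methyl-2-(triethylsilyloxy)-3-[(2S)-1-(triethylsilyloxy)propan-2-yl]-2-vinylcyclopropyl]methanol | OC[C@]1(C)[C@@H]([C@H](C)CO[Si](CC)(CC)CC)[C@@]1(O[Si](CC)(CC)CC)C=C | intermediate
11 | tert-butyldimethylsilyl ether of 10 | CC(C)(C)[Si](C)(C)OC[C@]1(C)[C@@H]([C@H](C)CO[Si](CC)(CC)CC)[C@@]1(O[Si](CC)(CC)CC)C=C | intermediate
12 | (2S)-2-[(1R,2S,3S)-3-[(tert-butyldimethylsilyloxy)methyl]-3-methyl-2-(triethylsilyloxy)-2-vinylcyclopropyl]propan-1-ol | CC(C)(C)[Si](C)(C)OC[C@]1(C)[C@@H]([C@H](C)CO)[C@@]1(O[Si](CC)(CC)CC)C=C | intermediate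
13 | (2S)-2-[(1R,2S,3S)-3-[(tert-butyldimethylsilyloxy)methyl]-3-methyl-2-(triethylsilyloxy)-2-vinylcyclopropyl]propanal | CC(C)(C)[Si](C)(C)OC[C@]1(C)[C@@H]([C@H](C)C=O)[C@@]1(O[Si](CC)(CC)CC)C=C | intermediate
14 | (1R,2S,3S,5S,7S)-7-[(tert-butyldimethylsilyloxy)methyl]-3-hydroxy-2,7-dimethylbicyclo[3.1.1]heptan-6-one | CC(C)(C)[Si](C)(C)OC[C@@]1(C)[C@@H]2C[C@H](O)[C@@H](C)[C@H]1C2=O | intermediate
15 | (1R,5S,7S)-7-[(tert-butyldimethylsilyloxy)methyl]-2,7-dimethylbicyclo[3.1.1]hept-2-en-6-one | CC(C)(C)[Si](C)(C)OC[C@@]1(C)[C@@H]2CC=C(C)[C@H]1C2=O | intermediate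
16 | (1R,5S,7S)-7-(hydroxymethyl)-2,7-dimethylbicyclo[3.1.1]hept-2-en-6-one | OC[C@@]1(C)[C@@H]2CC=C(C)[C@H]1C2=O | intermediate
17 | (1R,5S,7S)-2,7-dimethyl-6-oxobicyclo[3.1.1]hept-2-ene-7-carbaldehyde | O=C[C@@]1(C)[C@@H]2CC=C(C)[C@H]1C2=O | intermediate
18 | 3-methylbut-3-en-2-one | CC(=C)C(C)=O | starting material
19 | (1R,5S,7S)-7-[(1R)-1-hydroxy-4-methyl-3-oxopent-4-en-1-yl]-2,7-dimethylbicyclo[3.1.1]hept-2-en-6-one | C=C(C)C(=O)C[C@@H](O)[C@@]1(C)[C@@H]2CC=C(C)[C@H]1C2=O | intermediate
20 | triethylsilyl ether of 19 | C=C(C)C(=O)C[C@@H](O[Si](CC)(CC)CC)[C@@]1(C)[C@@H]2CC=C(C)[C@H]1C2=O | intermediate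
21 | tricyclic β-hydroxy ketone (C1–OSiEt3, C3 ketone, C5–OH, C8=C9) | CC[Si](CC)(CC)O[C@@H]1CC(=O)C(C)(C)[C@]2(O)[C@H]3CC=C(C)[C@@H]2[C@]31C | intermediate
22 | tricyclic diol (C1–OSiEt3, (3R)-C3–OH, C5–OH, C8=C9) | CC[Si](CC)(CC)O[C@@H]1C[C@@H](O)C(C)(C)[C@]2(O)[C@H]3CC=C(C)[C@@H]2[C@]31C | intermediate
23 | C3 3-methylbutanoate of 22 | CC[Si](CC)(CC)O[C@@H]1C[C@@H](OC(=O)CC(C)C)C(C)(C)[C@]2(O)[C@H]3CC=C(C)[C@@H]2[C@]31C | intermediate
24 | C5 methyl oxalate of 23 | CC[Si](CC)(CC)O[C@@H]1C[C@@H](OC(=O)CC(C)C)C(C)(C)[C@]2(OC(=O)C(=O)OC)[C@H]3CC=C(C)[C@@H]2[C@]31C | intermediate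
25 | C5-deoxygenated tricycle (C1–OSiEt3, C3–O-isovaleryl, C5–H, C8=C9) | CC[Si](CC)(CC)O[C@@H]1C[C@@H](OC(=O)CC(C)C)C(C)(C)[C@@H]2[C@H]3CC=C(C)[C@@H]2[C@]31C | intermediate
26 | tricyclic enone (C7 ketone, C8=C9, C1–OSiEt3, C3–O-isovaleryl) | CC[Si](CC)(CC)O[C@@H]1C[C@@H](OC(=O)CC(C)C)C(C)(C)[C@@H]2[C@H]3C(=O)C=C(C)[C@@H]2[C@]31C | intermediate
27 | C1 alcohol (C3–O-isovaleryl, C7 enone) | O[C@@H]1C[C@@H](OC(=O)CC(C)C)C(C)(C)[C@@H]2[C@H]3C(=O)C=C(C)[C@@H]2[C@]31C | intermediate
28 | target diester CNP0335239.1 | CC(C)=CC(=O)O[C@@H]1C[C@@H](OC(=O)CC(C)C)C(C)(C)[C@@H]2[C@H]3C(=O)C=C(C)[C@@H]2[C@]31C | target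

**Step count**

Total: 24 steps. Longest linear sequence: 23 steps (3 to 28, steps 2–24); step 1 is the only side branch.

**Steps most likely to fail**

Step 11 (Prins cyclisation with ring expansion). What may go wrong: the Lewis acid opens the silyloxycyclopropane or removes its silyl group before C7 reaches the aldehyde, or the closure is so slow that the aldehyde epimerises at C9 or oligomerises. Fallback, known reactions only: it sets out from compound 13 and returns at compound 14, and it separates the two bond formations. Vinylmagnesium bromide 6 is added to aldehyde 13 (Felkin–Anh control, THF, −78 °C) to give the C8 vinyl carbinol with OH syn to the C9 methyl, F1. Ring-closing metathesis of the two vinyl groups with the second-generation Grubbs catalyst RuCl2(=CHPh)(PCy3)(H2IMes) in CH2Cl2 at 40 °C then closes the six-membered ring, giving the 1-silyloxybicyclo[4.1.0]hept-2-en-4-ol F2, in which the ring carbon C7 comes from the Grignard reagent. N-Bromosuccinimide at −78 °C brings about the well-precedented halonium-induced ring expansion of the 1-alkenylcyclopropanol silyl ether: bromine adds to C7 anti to the cyclopropane and C11 shifts to C6, giving the C7 bromo hydroxy ketone F3. Bu3SnH with Et3B/air at low temperature removes the bromine and gives 14.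

Step 6 (asymmetric cyclopropanation). What may go wrong: β-hydride elimination of the carbenoid to methyl acrylate outruns addition to the hindered trisubstituted enol ether, the carbenoid attacks the terminal vinyl group, or facial and exo/endo selectivity are poor. Fallback: it does not branch from an intermediate of the route; it sets out from compound 6 as vinyl donor and from a new commercial ester, and it returns at compound 11. The cyclopropane is built from the C10=C11 alkene and C5 is introduced last. Methyl (R)-3-hydroxy-2-methylpropanoate F4 is silylated (Et3SiCl, imidazole) to the triethylsilyl ether F5. DIBAL-H at −78 °C gives (R)-2-methyl-3-(triethylsilyloxy)propanal F6. Wittig reaction with Ph3P=C(CH3)CO2Et gives ethyl (2E,4S)-2,4-dimethyl-5-(triethylsilyloxy)pent-2-enoate F7. DIBAL-H gives the E allylic alcohol F8, and t-BuMe2SiCl with imidazole gives its tert-butyldimethylsilyl ether F9. Dibromocarbene (CHBr3, KOt-Bu, pentane, 0 °C) adds stereospecifically to the E alkene; the facial isomers are diastereomers because of C9 and are separated to give the gem-dibromocyclopropane F10. Bromine–lithium exchange (n-BuLi, THF, −100 °C, then equilibration at −78 °C so that lithium sits cis to the side chain and bromine cis to C10–H) and trapping with 2-isopropoxy-4,4,5,5-tetramethyl-1,3,2-dioxaborolane gives the α-bromocyclopropyl pinacol boronate F11. Addition of 6 forms the boron ate complex, and a Matteson-type 1,2-shift of vinyl with inversion at C5 gives the 1-vinylcyclopropyl pinacol boronate F12, with boron cis to CH2OTBS. Oxidation with NaBO3·4H2O (retention) gives the cyclopropanol F13, and Et3SiCl with imidazole gives 11.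

Step 17 (reductive aldol closure of the seven-membered ring). What may go wrong: the copper enolate is protonated before it can reach the hindered C5 carbonyl along the compressed trajectory that the 1,3-bridge imposes, which leaves plain conjugate reduction, or the aldol reverts on work-up. Fallback: it sets out from compound 20 and returns at compound 21, and it replaces the hydride-triggered one-pot closure by an isolated halide and an electron-transfer Reformatsky closure, which forms the enolate irreversibly at −78 °C in the absence of a proton source. Conjugate hydrosilylation of 20 (Et3SiH, RhCl(PPh3)3 cat., benzene, 50 °C) gives the tetrasubstituted triethylsilyl enol ether F14. N-Bromosuccinimide in THF at −78 °C gives the tertiary α-bromo ketone F15. SmI2 in THF at −78 °C gives the trivalent samarium enolate, which closes onto the C5 ketone in a Reformatsky-type aldol to give 21.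

**Further compounds**

F1 | step 11 | C8 vinyl carbinol from 13 (OH syn to the C9 methyl) | CC(C)(C)[Si](C)(C)OC[C@]1(C)[C@@H]([C@H](C)[C@@H](O)C=C)[C@@]1(O[Si](CC)(CC)CC)C=C
F2 | step 11 | 1-silyloxybicyclo[4.1.0]hept-2-en-4-ol (ring C5–C6=C7–C8–C9–C10 fused to the cyclopropane) | CC(C)(C)[Si](C)(C)OC[C@]1(C)[C@H]2[C@H](C)[C@@H](O)C=C[C@@]12O[Si](CC)(CC)CC
F3 | step 11 | C7 bromo hydroxy ketone (7-bromo derivative of 14) | CC(C)(C)[Si](C)(C)OC[C@@]1(C)[C@@H]2[C@@H](Br)[C@H](O)[C@@H](C)[C@H]1C2=O
F4 | step 6 | methyl (R)-3-hydroxy-2-methylpropanoate | COC(=O)[C@H](C)CO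
F5 | step 6 | methyl (R)-2-methyl-3-(triethylsilyloxy)propanoate | COC(=O)[C@H](C)CO[Si](CC)(CC)CC
F6 | step 6 | (R)-2-methyl-3-(triethylsilyloxy)propanal | O=C[C@H](C)CO[Si](CC)(CC)CC
F7 | step 6 | ethyl (2E,4S)-2,4-dimethyl-5-(triethylsilyloxy)pent-2-enoate | CCOC(=O)/C(C)=C/[C@H](C)CO[Si](CC)(CC)CC
F8 | step 6 | (2E,4S)-2,4-dimethyl-5-(triethylsilyloxy)pent-2-en-1-ol | OC/C(C)=C/[C@H](C)CO[Si](CC)(CC)CC
F9 | step 6 | tert-butyldimethylsilyl ether of F8 | CC(C)(C)[Si](C)(C)OC/C(C)=C/[C@H](C)CO[Si](CC)(CC)CC
F10 | step 6 | gem-dibromocyclopropane (C5Br2; C10 and C11 as in 11) | CC(C)(C)[Si](C)(C)OC[C@]1(C)[C@@H]([C@H](C)CO[Si](CC)(CC)CC)C1(Br)Br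
F11 | step 6 | α-bromocyclopropyl pinacol boronate (boron cis to side chain) | CC(C)(C)[Si](C)(C)OC[C@]1(C)[C@@H]([C@H](C)CO[Si](CC)(CC)CC)[C@@]1(Br)B2OC(C)(C)C(C)(C)O2
F12 | step 6 | 1-vinylcyclopropyl pinacol boronate (boron cis to CH2OTBS) | CC(C)(C)[Si](C)(C)OC[C@]1(C)[C@@H]([C@H](C)CO[Si](CC)(CC)CC)[C@@]1(B2OC(C)(C)C(C)(C)O2)C=C
F13 | step 6 | 1-vinylcyclopropanol (free C5–OH form of 11) | CC(C)(C)[Si](C)(C)OC[C@]1(C)[C@@H]([C@H](C)CO[Si](CC)(CC)CC)[C@@]1(O)C=C
F14 | step 17 | triethylsilyl enol ether of the C3 ketone (C3=C4) from 20 | CC(C)=C(O[Si](CC)(CC)CC)C[C@@H](O[Si](CC)(CC)CC)[C@@]1(C)[C@@H]2CC=C(C)[C@H]1C2=O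
F15 | step 17 | C4 bromo ketone | CC(C)(Br)C(=O)C[C@@H](O[Si](CC)(CC)CC)[C@@]1(C)[C@@H]2CC=C(C)[C@H]1C2=O
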